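**Strategy.** Ring A of the trans-decalin is cut into a C8a=C1–C2=C3 diene and a C4=C4a alkene that the C5–C8 chain of ring B already links. One intramolecular Diels–Alder reaction of an open-chain (E)-1,3,9-decatriene therefore forms C3–C4 and C4a–C8a, closes rings A and B together and sets the quaternary C4a and C8a from the single C7 stereocentre, which comes from (R)-α-terpineol. The feature exploited is the 1,4-relationship in ring A between the oxygenated, methyl-bearing C2 and the methyl-bearing C4a next to the ring-fusion CH, the pattern of a 2-methyldiene adding to an isopropenyl group. The resulting C1=C2 olefin is then converted into the axial tertiary ether, on which the honokiol biaryl is built.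

Key step: step 5

Remark on locants: all bicyclic compounds are numbered as the terpene part of the target: C1, C2 (bears CH3 and O), C3, C4, C4a (angular CH3), C5, C6, C7 (bears the propan-2-yl side chain), C8, C8a (ring-fusion H). Ring A = C1–C4, C4a, C8a; ring B = C4a, C5–C8, C8a. The target is (2R,4aS,7R,8aS): trans-fused, C2–O axial, C7 side chain equatorial and cis to the C4a methyl.

Assumption: 2-allyl-4-bromophenol is taken as a catalogue compound (otherwise it follows from 4-bromophenol by O-allylation and Claisen rearrangement).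

**Route**

Step 1
Reactants: 1 (R)-α-terpineol
Product: 2 triethyl({2-[(1R)-4-methylcyclohex-3-en-1-yl]propan-2-yl}oxy)silane
Conditions: TESOTf, 2,6-lutidine, CH2Cl2, 0 °C
Reagents that add atoms: triethylsilyl trifluoromethanesulfonate, CC[Si](CC)(CC)OS(=O)(=O)C(F)(F)F
Why: Silylation of a tertiary alcohol with a silyl triflate; no stereocentre is touched, and the bulky C(CH3)2OSiEt3 group later serves as the conformational anchor of the key step.

Step 2
Reactants: 2 triethyl({2-[(1R)-4-methylcyclohex-3-en-1-yl]propan-2-yl}oxy)silane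
Product: 4 (3R)-6-oxo-3-[2-(triethylsilyloxy)propan-2-yl]heptanal, via ozonide 3 (not isolated)
Conditions: O3, CH2Cl2, −78 °C; then PPh3, −78 °C → rt
Reagents that add atoms: ozone, [O-][O+]=O
Why: Ozonolysis with reductive work-up cleaves the only C=C bond to the 1,6-keto aldehyde; the stereocentre is not involved and stays R.

Step 3
Reactants: 4 (3R)-6-oxo-3-[2-(triethylsilyloxy)propan-2-yl]heptanal
Product: 5 (3E,6R)-6-[2-(triethylsilyloxy)propan-2-yl]dec-3-ene-2,9-dione
Conditions: Ph3P=CHC(O)CH3, CH2Cl2, rt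
Reagents that add atoms: 1-(triphenylphosphoranylidene)propan-2-one, CC(=O)C=P(c1ccccc1)(c1ccccc1)c1ccccc1
Why: Wittig olefination with a stabilized ylide, which should react with the aldehyde and not with the methyl ketone and give the (E)-enone; no stereocentre is formed.

Step 4
Reactants: 5 (3E,6R)-6-[2-(triethylsilyloxy)propan-2-yl]dec-3-ene-2,9-dione
Product: 6 (3E,6R)-2,9-dimethyl-6-[2-(triethylsilyloxy)propan-2-yl]deca-1,3,9-triene
Conditions: Ph3PCH3Br (3 equiv), KOtBu (2.8 equiv), THF, 0 °C → rt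
Reagents that add atoms: methyltriphenylphosphonium bromide, C[P+](c1ccccc1)(c1ccccc1)c1ccccc1.[Br-]
Why: Double Wittig methylenation turns the enone into the 2-methyl-1,3-diene (1,2-addition at the carbonyl) and the saturated ketone into the 1,1-disubstituted dienophile; the E olefin is kept and no stereocentre is formed.

Step 5
Reactants: 6 (3E,6R)-2,9-dimethyl-6-[2-(triethylsilyloxy)propan-2-yl]deca-1,3,9-triene
Product: 7 (4aS,7R,8aS)-2,4a-dimethyl-7-[2-(triethylsilyloxy)propan-2-yl]-3,4,4a,5,6,7,8,8a-octahydronaphthalene (trans-fused, C1=C2 olefin)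
Conditions: toluene (0.01 M), BHT (10 mol %), sealed tube, 220 °C
Reagents that add atoms: none
Why: A thermal, concerted and suprafacial [4+2] cycloaddition (type 1 intramolecular Diels–Alder reaction) joins the diene terminus C3 to C4 and the diene terminus C8a to C4a; the closest known reaction type is the thermal cyclization of unactivated (E)-1,3,9-decatrienes to octalins. Ring A is closed as the new cyclohexene by the cycloaddition itself, and ring B is closed as a six-membered ring in the fused mode through the C4a–C8a bond, because the four-carbon tether cannot reach the bridged regiochemistry. C8a and C4a are set together: the E diene and the anti, chair-like folding of the tether (tether exo, C4a methyl under the diene) should give the trans ring fusion. Their absolute sense comes from C7, whose very bulky C(CH3)2OSiEt3 group should sit equatorial in the chair-like tether, which places the C4a methyl cis to it. The step therefore needs anti over syn folding and one face of the dienophile; the second is secured by the equatorial anchor, the first is only a moderate preference, so the cis-fused isomer is the expected by-product to be removed by chromatography.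

Step 6
Reactants: 7 (4aS,7R,8aS)-2,4a-dimethyl-7-[2-(triethylsilyloxy)propan-2-yl]-3,4,4a,5,6,7,8,8a-octahydronaphthalene
Product: 8 (1S,2R,4aS,7R,8aR)-1,2-epoxy-2,4a-dimethyl-7-[2-(triethylsilyloxy)propan-2-yl]decahydronaphthalene (epoxide oxygen trans to the C4a methyl)
Conditions: mCPBA, NaHCO3, CH2Cl2, 0 °C
Reagents that add atoms: 3-chloroperoxybenzoic acid, OOC(=O)c1cccc(Cl)c1
Why: Prilezhaev epoxidation of the only olefin, in which the peracid should approach the face opposite to the axial C4a methyl (1,3-related to C1), as in the analogous steroidal ring A olefins, so that the oxygen lies on the face of the C8a hydrogen.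

Step 7
Reactants: 8 (1S,2R,4aS,7R,8aR)-1,2-epoxy-2,4a-dimethyl-7-[2-(triethylsilyloxy)propan-2-yl]decahydronaphthalene
Product: 9 (2R,4aS,7R,8aS)-2,4a-dimethyl-7-[2-(triethylsilyloxy)propan-2-yl]decahydronaphthalen-2-ol (axial OH, equatorial C2 methyl)
Conditions: LiAlH4, THF, reflux
Reagents that add atoms: none
Why: Hydride opening of the epoxide (SN2, trans-diaxial, Fürst–Plattner rule) at the less substituted C1 leaves the C2–O bond untouched, so the tertiary alcohol keeps its oxygen axial and its methyl equatorial.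

Step 8
Reactants: 10 4-bromo-2-chloro-1-iodobenzene
Product: 12 (4-bromo-2-chlorophenyl)(2,4,6-trimethoxyphenyl)iodonium 4-methylbenzenesulfonate, via hydroxy(tosyloxy)iodoarene 11 (not isolated)
Conditions: mCPBA, TsOH·H2O, MeCN, 75 °C; then 1,3,5-trimethoxybenzene, 75 °C → rt; Et2O precipitation
Reagents that add atoms: 3-chloroperoxybenzoic acid, OOC(=O)c1cccc(Cl)c1 (oxygen of 11); 4-methylbenzenesulfonic acid monohydrate, Cc1ccc(cc1)S(=O)(=O)O.O; 1,3,5-trimethoxybenzene, COc1cc(OC)cc(OC)c1
Why: One-pot oxidation of the aryl iodide to trivalent iodine and electrophilic aromatic substitution on 1,3,5-trimethoxybenzene, the established access to aryl(trimethoxyphenyl)iodonium tosylates; no stereocentre is involved.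

Step 9
Reactants: 9 (2R,4aS,7R,8aS)-2,4a-dimethyl-7-[2-(triethylsilyloxy)propan-2-yl]decahydronaphthalen-2-ol; 12 (4-bromo-2-chlorophenyl)(2,4,6-trimethoxyphenyl)iodonium 4-methylbenzenesulfonate
Product: 14 (2R,4aS,7R,8aS)-2-(4-bromo-2-chlorophenoxy)-2,4a-dimethyl-7-[2-(triethylsilyloxy)propan-2-yl]decahydronaphthalene, via sodium alkoxide 13 (not isolated)
Conditions: NaH, toluene, 50 °C; then 12, rt → 40 °C
Reagents that add atoms: sodium hydride, [Na+].[H-] (sodium of 13)
Why: Metal-free O-arylation of a tertiary alkoxide with a diaryliodonium salt (ligand exchange at iodine, then ligand coupling), in which the electron-poor ortho-chloro aryl group should be transferred and the trimethoxyphenyl group stay on iodine; the C2–O bond is not broken, so C2 keeps its configuration.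

Step 10
Reactants: 14 (2R,4aS,7R,8aS)-2-(4-bromo-2-chlorophenoxy)-2,4a-dimethyl-7-[2-(triethylsilyloxy)propan-2-yl]decahydronaphthalene
Product: 15 (2R,4aS,7R,8aS)-2-(4-allyl-2-chlorophenoxy)-2,4a-dimethyl-7-[2-(triethylsilyloxy)propan-2-yl]decahydronaphthalene
Conditions: allylB(pin), Pd(dppf)Cl2 (5 mol %), K2CO3, 1,4-dioxane/H2O (5:1), 80 °C
Reagents that add atoms: 2-allyl-4,4,5,5-tetramethyl-1,3,2-dioxaborolane, C=CCB1OC(C)(C)C(C)(C)O1
Why: Suzuki–Miyaura allylation of the aryl bromide, which should undergo oxidative addition far faster than the hindered aryl chloride; no stereocentre is affected.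

Step 11
Reactants: 16 2-allyl-4-bromophenol
Product: 17 2-allyl-4-(4,4,5,5-tetramethyl-1,3,2-dioxaborolan-2-yl)phenol
Conditions: B2pin2, Pd(dppf)Cl2 (3 mol %), KOAc, 1,4-dioxane, 85 °C
Reagents that add atoms: bis(pinacolato)diboron, CC1(C)OB(OC1(C)C)B1OC(C)(C)C(C)(C)O1
Why: Miyaura borylation of the aryl bromide, which tolerates the free phenol and the allyl group; no stereocentre is present.

Step 12
Reactants: 15 (2R,4aS,7R,8aS)-2-(4-allyl-2-chlorophenoxy)-2,4a-dimethyl-7-[2-(triethylsilyloxy)propan-2-yl]decahydronaphthalene; 17 2-allyl-4-(4,4,5,5-tetramethyl-1,3,2-dioxaborolan-2-yl)phenol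
Product: 18 3',5-diallyl-2-{[(2R,4aS,7R,8aS)-2,4a-dimethyl-7-[2-(triethylsilyloxy)propan-2-yl]decahydronaphthalen-2-yl]oxy}biphenyl-4'-ol
Conditions: Pd(OAc)2 (5 mol %), SPhos (10 mol %), K3PO4, toluene/H2O (10:1), 90 °C
Reagents that add atoms: none
Why: Suzuki–Miyaura coupling of an ortho-alkoxy aryl chloride, for which the bulky electron-rich biaryl phosphine SPhos is suited; it completes the honokiol biaryl without touching a stereocentre.

Step 13
Reactants: 18 3',5-diallyl-2-{[(2R,4aS,7R,8aS)-2,4a-dimethyl-7-[2-(triethylsilyloxy)propan-2-yl]decahydronaphthalen-2-yl]oxy}biphenyl-4'-ol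
Product: 19 3',5-diallyl-2-{[(2R,4aS,7R,8aS)-7-(2-hydroxypropan-2-yl)-2,4a-dimethyldecahydronaphthalen-2-yl]oxy}biphenyl-4'-ol (CNP0342687.1)
Conditions: TBAF, THF, rt → 40 °C; aq. NH4Cl
Reagents that add atoms: none
Why: Fluoride cleavage of the triethylsilyl ether under basic conditions, which should leave the acid-sensitive tertiary alkyl aryl ether, the allyl groups and all four stereocentres untouched.

**Compound list**

1 | (R)-α-terpineol, 2-[(1R)-4-methylcyclohex-3-en-1-yl]propan-2-ol | CC1=CC[C@@H](CC1)C(C)(C)O | starting material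
2 | triethyl({2-[(1R)-4-methylcyclohex-3-en-1-yl]propan-2-yl}oxy)silane | CC1=CC[C@@H](CC1)C(C)(C)O[Si](CC)(CC)CC | intermediate
3 | (4R)-1-methyl-4-[2-(triethylsilyloxy)propan-2-yl]-7,8,9-trioxabicyclo[4.2.1]nonane (secondary ozonide of 2, bridgehead carbons as a mixture) | CC12CC[C@@H](C(C)(C)O[Si](CC)(CC)CC)CC(OO1)O2 | intermediate (not isolated)
4 | (3R)-6-oxo-3-[2-(triethylsilyloxy)propan-2-yl]heptanal | O=CC[C@@H](CCC(C)=O)C(C)(C)O[Si](CC)(CC)CC | intermediate
5 | (3E,6R)-6-[2-(triethylsilyloxy)propan-2-yl]dec-3-ene-2,9-dione | CC(=O)/C=C/C[C@@H](CCC(C)=O)C(C)(C)O[Si](CC)(CC)CC | intermediate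
6 | (3E,6R)-2,9-dimethyl-6-[2-(triethylsilyloxy)propan-2-yl]deca-1,3,9-triene | C=C(C)/C=C/C[C@@H](CCC(C)=C)C(C)(C)O[Si](CC)(CC)CC | intermediate
7 | (4aS,7R,8aS)-2,4a-dimethyl-7-[2-(triethylsilyloxy)propan-2-yl]-3,4,4a,5,6,7,8,8a-octahydronaphthalene | CC1=C[C@@H]2C[C@H](C(C)(C)O[Si](CC)(CC)CC)CC[C@@]2(C)CC1 | intermediate
8 | (1S,2R,4aS,7R,8aR)-1,2-epoxy-2,4a-dimethyl-7-[2-(triethylsilyloxy)propan-2-yl]decahydronaphthalene | C[C@@]12CC[C@]3(C)CC[C@@H](C(C)(C)O[Si](CC)(CC)CC)C[C@H]3[C@@H]1O2 | intermediate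
9 | (2R,4aS,7R,8aS)-2,4a-dimethyl-7-[2-(triethylsilyloxy)propan-2-yl]decahydronaphthalen-2-ol | O[C@]1(C)CC[C@]2(C)CC[C@@H](C(C)(C)O[Si](CC)(CC)CC)C[C@H]2C1 | intermediate
10 | 4-bromo-2-chloro-1-iodobenzene | Clc1cc(Br)ccc1I | starting material
11 | 4-bromo-2-chloro-1-[hydroxy(tosyloxy)iodo]benzene | Cc1ccc(cc1)S(=O)(=O)OI(O)c1ccc(Br)cc1Cl | intermediate (not isolated)
12 | (4-bromo-2-chlorophenyl)(2,4,6-trimethoxyphenyl)iodonium 4-methylbenzenesulfonate | COc1cc(OC)c([I+]c2ccc(Br)cc2Cl)c(OC)c1.Cc1ccc(cc1)S(=O)(=O)[O-] | intermediate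
13 | sodium (2R,4aS,7R,8aS)-2,4a-dimethyl-7-[2-(triethylsilyloxy)propan-2-yl]decahydronaphthalen-2-olate | [Na+].[O-][C@]1(C)CC[C@]2(C)CC[C@@H](C(C)(C)O[Si](CC)(CC)CC)C[C@H]2C1 | intermediate (not isolated)
14 | (2R,4aS,7R,8aS)-2-(4-bromo-2-chlorophenoxy)-2,4a-dimethyl-7-[2-(triethylsilyloxy)propan-2-yl]decahydronaphthalene | Clc1cc(Br)ccc1O[C@]2(C)CC[C@]3(C)CC[C@@H](C(C)(C)O[Si](CC)(CC)CC)C[C@H]3C2 | intermediate
15 | (2R,4aS,7R,8aS)-2-(4-allyl-2-chlorophenoxy)-2,4a-dimethyl-7-[2-(triethylsilyloxy)propan-2-yl]decahydronaphthalene | C=CCc1ccc(O[C@]2(C)CC[C@]3(C)CC[C@@H](C(C)(C)O[Si](CC)(CC)CC)C[C@H]3C2)c(Cl)c1 | intermediate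
16 | 2-allyl-4-bromophenol | C=CCc1cc(Br)ccc1O | starting material
17 | 2-allyl-4-(4,4,5,5-tetramethyl-1,3,2-dioxaborolan-2-yl)phenol | C=CCc1cc(ccc1O)B1OC(C)(C)C(C)(C)O1 | intermediate
18 | 3',5-diallyl-2-{[(2R,4aS,7R,8aS)-2,4a-dimethyl-7-[2-(triethylsilyloxy)propan-2-yl]decahydronaphthalen-2-yl]oxy}biphenyl-4'-ol | C=CCc1ccc(O[C@]2(C)CC[C@]3(C)CC[C@@H](C(C)(C)O[Si](CC)(CC)CC)C[C@H]3C2)c(-c2ccc(O)c(CC=C)c2)c1 | intermediate
19 | 3',5-diallyl-2-{[(2R,4aS,7R,8aS)-7-(2-hydroxypropan-2-yl)-2,4a-dimethyldecahydronaphthalen-2-yl]oxy}biphenyl-4'-ol | C=CCc1ccc(O[C@]2(C)CC[C@]3(C)CC[C@@H](C(C)(C)O)C[C@H]3C2)c(-c2ccc(O)c(CC=C)c2)c1 | target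

**Step count and risks**

Total steps: 13. Longest linear sequence: 11 steps (steps 1–7, 9, 10, 12, 13). Steps 8 and 11 are side branches.

Steps most likely to fail:

1. Step 5. Syn folding of the tether may compete with anti folding, so the ring fusion may form with poor selectivity, and the unactivated dienophile may react sluggishly at a temperature where the triene polymerizes. The fallback sets out from 5 and comes back at 9; it keeps the same two-bond cycloaddition but makes the C8a centre correctable.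
   - One equivalent of Ph3P=CH2 (THF, −78 → 0 °C) should methylenate only the saturated ketone and give the mono-methylenated enone F1.
   - TBSOTf/Et3N (CH2Cl2, 0 °C) converts the enone into the electron-rich 2-silyloxy triene F2.
   - Its intramolecular Diels–Alder reaction (toluene, 190 °C) gives the bicyclic silyl enol ether F3 as a mixture at C8a.
   - Saegusa–Ito oxidation (Pd(OAc)2, MeCN, rt) erases C8a and gives the C1=C8a octalenone F4.
   - Dissolving-metal reduction (Li, NH3, THF, t-BuOH, −78 °C) sets the trans ring fusion and gives the trans-decalone F5.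
   - MeTi(OiPr)3 (Et2O, −30 °C → rt) adds the methyl group from the equatorial side and gives 9.

2. Step 9. Ligand coupling at the hindered axial tertiary alkoxide may be slow, so base-induced aryne formation from the iodonium salt or its decomposition may take over. The fallback sets out from 9 and comes back at 14; it uses nucleophilic aromatic substitution.
   - The potassium alkoxide of 9 (KH, THF, 0 °C) displaces fluoride from 3-chloro-4-fluoronitrobenzene to give the nitroaryl ether F6.
   - Fe/NH4Cl (EtOH/H2O, 70 °C) reduces it to the aniline F7.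
   - Sandmeyer bromination (t-BuONO, CuBr2, MeCN, 0 °C → rt) gives 14.

3. Step 12. Oxidative addition into the aryl chloride next to the bulky tertiary alkoxy group may be slow, while the electron-rich hydroxyphenyl boronate is lost by protodeboronation. The fallback sets out from 15 and comes back at 18; it reverses the roles of the partners.
   - Miyaura borylation of 15 (B2pin2, Pd2(dba)3, XPhos, KOAc, 1,4-dioxane, 100 °C) gives the aryl boronate F8.
   - Suzuki–Miyaura coupling of F8 with the reactive aryl bromide 16 (Pd(dppf)Cl2, K2CO3, 1,4-dioxane/H2O, 80 °C) gives 18.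

**Further compounds**

F1 | step 5 | (3E,6R)-9-methyl-6-[2-(triethylsilyloxy)propan-2-yl]deca-3,9-dien-2-one | CC(=O)/C=C/C[C@@H](CCC(C)=C)C(C)(C)O[Si](CC)(CC)CC
F2 | step 5 | (3E,6R)-2-(tert-butyldimethylsilyloxy)-9-methyl-6-[2-(triethylsilyloxy)propan-2-yl]deca-1,3,9-triene | C=C(O[Si](C)(C)C(C)(C)C)/C=C/C[C@@H](CCC(C)=C)C(C)(C)O[Si](CC)(CC)CC
F3 | step 5 | (4aS,7R)-2-(tert-butyldimethylsilyloxy)-4a-methyl-7-[2-(triethylsilyloxy)propan-2-yl]-3,4,4a,5,6,7,8,8a-octahydronaphthalene (both C8a epimers) | CC(C)(C)[Si](C)(C)OC1=CC2C[C@H](C(C)(C)O[Si](CC)(CC)CC)CC[C@@]2(C)CC1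
F4 | step 5 | (4aS,7R)-4a-methyl-7-[2-(triethylsilyloxy)propan-2-yl]-4,4a,5,6,7,8-hexahydronaphthalen-2(3H)-one | O=C1C=C2C[C@H](C(C)(C)O[Si](CC)(CC)CC)CC[C@@]2(C)CC1
F5 | step 5 | (4aS,7R,8aS)-4a-methyl-7-[2-(triethylsilyloxy)propan-2-yl]octahydronaphthalen-2(1H)-one | O=C1C[C@@H]2C[C@H](C(C)(C)O[Si](CC)(CC)CC)CC[C@@]2(C)CC1
F6 | step 9 | (2R,4aS,7R,8aS)-2-(2-chloro-4-nitrophenoxy)-2,4a-dimethyl-7-[2-(triethylsilyloxy)propan-2-yl]decahydronaphthalene | [O-][N+](=O)c1ccc(O[C@]2(C)CC[C@]3(C)CC[C@@H](C(C)(C)O[Si](CC)(CC)CC)C[C@H]3C2)c(Cl)c1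
F7 | step 9 | 3-chloro-4-{[(2R,4aS,7R,8aS)-2,4a-dimethyl-7-[2-(triethylsilyloxy)propan-2-yl]decahydronaphthalen-2-yl]oxy}aniline | Nc1ccc(O[C@]2(C)CC[C@]3(C)CC[C@@H](C(C)(C)O[Si](CC)(CC)CC)C[C@H]3C2)c(Cl)c1
F8 | step 12 | (2R,4aS,7R,8aS)-2-[4-allyl-2-(4,4,5,5-tetramethyl-1,3,2-dioxaborolan-2-yl)phenoxy]-2,4a-dimethyl-7-[2-(triethylsilyloxy)propan-2-yl]decahydronaphthalene | C=CCc1ccc(O[C@]2(C)CC[C@]3(C)CC[C@@H](C(C)(C)O[Si](CC)(CC)CC)C[C@H]3C2)c(c1)B1OC(C)(C)C(C)(C)O1
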